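The constants stand in the two earlier runs, and a quick number can be had from them by counting.

| setting | alder | elm | eta | alpha | beta | theta | zeta |
|---|---|---|---|---|---|---|---|
| solid substrate | 1.6 mM | 16 mM | 1.2 mM | 2.5 mM | 5.0 mM | 3.0 mM | 10 mM |
| remark | run made earlier | run made earlier |  |  |  |  |  |
| time |  |  | 2.0 min | 2.0 min | 2.0 min | 2.0 min | 2.0 min |

| run | time / s | target / % | solid substrate / % |
|---|---|---|---|
| alder | 10.0 | 22.5 | 0.3 |
| alder | 20.0 | 38.9 | 0 |
| alder | 40.0 | 57.2 | 0.4 |
| alder | 60.0 | 67.1 | 0.3 |
| elm | 10.0 | 4.6 | 81.3 |
| elm | 20.0 | 12.4 | 73.2 |
| elm | 40.0 | 28.2 | 57.1 |
| elm | 60.0 | 44.2 | 41.4 |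

(scatter of a reading: 0.3 percentage points)

- in percentages every species weighs as the solid substrate in it: one target counts as two
- as a solid, counted per litre of solution: solid substrate
- what was read earlier has a scatter of 0.3 percentage points, one standard deviation
- at the start none of the solid substrate is in solution
- what has only dissolved of solid substrate counts as not reacted

* ranking by amount of target, in percent of the solid substrate charged, from high to low, at 2.0 min (eta / alpha / beta / theta / zeta)
* the amount of target, in percent of the solid substrate charged of the flask you put first, at 2.0 min
* the amount of target, in percent of the solid substrate charged of the flask you put last, at 2.0 min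

In the alder run the solid substrate reads 0.3 % by 10.0 s. The inverse of the unreacted fraction then climbs in a straight line, which gives a second-order constant of 0.0219 mM⁻¹ s⁻¹ after a lag of 1.85 s.

In the elm run solid stays, and [dissolved solid substrate] holds near 2.33 mM, a steady state. Target grows there at a constant pace. That pace, the charged substrate turned into target per second, is the drain, 0.127 mM s⁻¹, after a lag of 4.40 s.

Turnovers are the drain times the time after the lag, divided by the charge. While solid lies in a flask, that count is reckoned as its target share.

Zeta counts 1.47 turnovers by 2.0 min, more than one. Its solid is therefore reckoned gone at 64.7 s, and second-order decay from the steady level then gives 93.9 % target. Eta, charged with 1.2 mM, lies below that level, so it is reckoned as decaying from its charge, to 75.6 % target.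

This reckoning covers zeta and eta and stops there; the ranking of the flasks is the forecast's. The forecast says “any flask holding solid runs at a fixed rate until the solid is gone”. It gives zeta > beta > theta > alpha > eta, with 94 % (92.5 % to 95 %) for zeta and 75.7 % (74.5 % to 77 %) for eta.

The flasks give zeta > beta > theta > alpha > eta, with 93.9 % in zeta and 75.8 % in eta.

    solid substrate ⇌ starting material, rate k1*(cs1 - [starting material]) while solid is left; crystals form when [starting material] > cs1 (solubility = 2.90 mM, k = 0.250 s⁻¹)
    2 starting material → target (k = 11.0 M⁻¹ s⁻¹)

At 1.00 min zeta holds 6.04 % solid, the drain counts 70.7 %, and zeta stands at 70.0 % target. A neighbour of zeta, charged with 17 mM, holds 0.189 % solid at 2.00 min; the drain counts 86.4 %, and that neighbour stands at 85.7 % target.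

(Readings and results were generated by integration with constants of no real substance, and the scatter is random.)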